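**Assumption:** the target has no stereocentre and no hindered axis, so it is achiral; "single enantiomer" is taken to mean the constitution given by the SMILES. The route is a proposal from first principles and has not been run.

## Retrosynthetic overview

1. Target 9 ⇐ aldehyde 7: the ring B C–OH comes from C–CHO by Baeyer–Villiger oxidation and formate cleavage.
2. 7 ⇐ 5: phenol-directed dibromination of ring A, while the formyl group keeps ring B inert.
3. 5 ⇐ 3 + catechol 4: the diaryl ether C–O bond is made by SNAr at the C–F ortho to the formyl group.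
4. 3 ⇐ 1: double electrophilic bromination, with CHO, F and Br all directing to C3 and C5.
5. No ring is built: ring B comes from arene 1 and ring A from catechol 4, joined in step 2.

## Route

Step 1
Reactants: 1 2-bromo-6-fluorobenzaldehyde
Product: 3 2,3,5-tribromo-6-fluorobenzaldehyde, via 2,3-dibromo-6-fluorobenzaldehyde 2 (not isolated)
Conditions: NBS (2.4 equiv), conc. H2SO4, 60 °C
Reagents that add atoms: N-bromosuccinimide (NBS), O=C1CCC(=O)N1Br
Why: Electrophilic aromatic bromination (SEAr) with acid-activated NBS, in which CHO (meta) and F and Br (ortho/para) all direct to C3 and C5, so the first bromine enters para to F and the second ortho to F while the protonated formyl group resists oxidation; no stereocentre is formed.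

Step 2
Reactants: 3 2,3,5-tribromo-6-fluorobenzaldehyde; 4 catechol (benzene-1,2-diol, 3 equiv)
Product: 5 2,3,5-tribromo-6-(2-hydroxyphenoxy)benzaldehyde
Conditions: K2CO3 (1.2 equiv), DMF, 0 °C → rt, N2
Reagents that add atoms: none
Why: Nucleophilic aromatic substitution (SNAr through a Meisenheimer complex), in which the catechol monoanion displaces the fluoride ortho to the formyl group far faster than any bromide, and excess catechol at room temperature limits reaction to one oxygen; no stereocentre is formed.

Step 3
Reactants: 5 2,3,5-tribromo-6-(2-hydroxyphenoxy)benzaldehyde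
Product: 7 2,3,5-tribromo-6-(3,5-dibromo-2-hydroxyphenoxy)benzaldehyde, via monobrominated phenol 6 (not isolated)
Conditions: Br2 (2.05 equiv), AcOH, rt
Reagents that add atoms: bromine, BrBr
Why: Phenol-directed electrophilic bromination (SEAr), in which the free OH of ring A directs first para and then ortho, while ring B, carrying CHO and three bromines, does not react; no stereocentre is formed.

Step 4
Reactants: 7 2,3,5-tribromo-6-(3,5-dibromo-2-hydroxyphenoxy)benzaldehyde
Product: 9 2,3,5-tribromo-6-(3,5-dibromo-2-hydroxyphenoxy)phenol, via aryl formate 8 (not isolated)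
Conditions: mCPBA (2.5 equiv), CH2Cl2, 40 °C; then HCl (cat.), MeOH, rt
Reagents that add atoms: 3-chloroperoxybenzoic acid (mCPBA), OOC(=O)c1cccc(Cl)c1
Why: Baeyer–Villiger oxidation, in which the ortho-aryloxy oxygen and the di-ortho substitution favour aryl over hydride migration in the Criegee adduct to give the formate, which acid-catalysed methanolysis cleaves to the phenol; no stereocentre is formed.

## Compound list

1 | 2-bromo-6-fluorobenzaldehyde | O=Cc1c(F)cccc1Br | starting material
2 | 2,3-dibromo-6-fluorobenzaldehyde | O=Cc1c(F)ccc(Br)c1Br | intermediate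
3 | 2,3,5-tribromo-6-fluorobenzaldehyde | O=Cc1c(F)c(Br)cc(Br)c1Br | intermediate
4 | catechol (benzene-1,2-diol) | Oc1ccccc1O | starting material
5 | 2,3,5-tribromo-6-(2-hydroxyphenoxy)benzaldehyde | O=Cc1c(Oc2ccccc2O)c(Br)cc(Br)c1Br | intermediate
6 | 2,3,5-tribromo-6-(5-bromo-2-hydroxyphenoxy)benzaldehyde | O=Cc1c(Oc2cc(Br)ccc2O)c(Br)cc(Br)c1Br | intermediate
7 | 2,3,5-tribromo-6-(3,5-dibromo-2-hydroxyphenoxy)benzaldehyde | O=Cc1c(Oc2cc(Br)cc(Br)c2O)c(Br)cc(Br)c1Br | intermediate
8 | 2,3,5-tribromo-6-(3,5-dibromo-2-hydroxyphenoxy)phenyl formate | O=COc1c(Oc2cc(Br)cc(Br)c2O)c(Br)cc(Br)c1Br | intermediate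
9 | 2,3,5-tribromo-6-(3,5-dibromo-2-hydroxyphenoxy)phenol (= 3,5,6-tribromo-2-(3,5-dibromo-2-hydroxyphenoxy)phenol) | Oc1c(Oc2cc(Br)cc(Br)c2O)c(Br)cc(Br)c1Br | target

## Step count

Total steps: 4. Longest linear sequence: 4 steps (1 → 3 → 5 → 7 → 9).

## Steps most likely to fail, with fallbacks

**Step 4 (highest risk).** On this electron-poor, di-ortho-substituted aldehyde, hydride migration to the benzoic acid may compete with aryl migration. The fallback sets out from 7 and comes back at 9. It replaces the formyl group by an acetyl group, so that the only competitor of aryl migration is the poorly migrating methyl group. MeMgBr (2.2 equiv, the first equivalent deprotonates the phenol) in THF at −78 °C gives racemic 1-[2,3,5-tribromo-6-(3,5-dibromo-2-hydroxyphenoxy)phenyl]ethan-1-ol F1, whose stereocentre is erased in the next operation. Dess–Martin periodinane with NaHCO3 in CH2Cl2 gives 1-[2,3,5-tribromo-6-(3,5-dibromo-2-hydroxyphenoxy)phenyl]ethan-1-one F2. Baeyer–Villiger oxidation with CF3CO3H (from urea·H2O2 and (CF3CO)2O, Na2HPO4, CH2Cl2, 0 °C → rt) gives 2,3,5-tribromo-6-(3,5-dibromo-2-hydroxyphenoxy)phenyl acetate F3. K2CO3 in MeOH, then acid work-up, cleaves the acetate to 9.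

**Step 1.** The second bromination is on a strongly deactivated ring and may stall at 2 or erode the aldehyde. The fallback uses no numbered compound of the route as its start: commercial 1,2,4-tribromo-5-fluorobenzene F4 takes the place of 1, and the fallback comes back at 3. Here the bromines are already in place and the formyl group is introduced last. Directed magnesiation with TMPMgCl·LiCl (TMP = 2,2,6,6-tetramethylpiperidide) in THF at −20 °C removes the most acidic proton, the one flanked by F and Br, to give (2,3,5-tribromo-6-fluorophenyl)magnesium chloride F5. Quenching with DMF and aqueous NH4Cl work-up gives 3.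

**Step 2.** The second catechol oxygen may react further, either by bis-arylation or by displacing a bromide (ortho to CHO, or intramolecularly to a dibenzodioxin). The fallback sets out from 3 and comes back at 5. It uses a mono-protected nucleophile: 2-methoxyphenol F6 with K2CO3 in DMF at rt gives 2,3,5-tribromo-6-(2-methoxyphenoxy)benzaldehyde F7 by the same SNAr. BBr3 in CH2Cl2 at −78 → 0 °C then cleaves the methyl ether to 5.

## Further compounds

F1 | step 4 | 1-[2,3,5-tribromo-6-(3,5-dibromo-2-hydroxyphenoxy)phenyl]ethan-1-ol (racemic) | CC(O)c1c(Oc2cc(Br)cc(Br)c2O)c(Br)cc(Br)c1Br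
F2 | step 4 | 1-[2,3,5-tribromo-6-(3,5-dibromo-2-hydroxyphenoxy)phenyl]ethan-1-one | CC(=O)c1c(Oc2cc(Br)cc(Br)c2O)c(Br)cc(Br)c1Br
F3 | step 4 | 2,3,5-tribromo-6-(3,5-dibromo-2-hydroxyphenoxy)phenyl acetate | CC(=O)Oc1c(Oc2cc(Br)cc(Br)c2O)c(Br)cc(Br)c1Br
F4 | step 1 | 1,2,4-tribromo-5-fluorobenzene | Fc1cc(Br)c(Br)cc1Br
F5 | step 1 | (2,3,5-tribromo-6-fluorophenyl)magnesium chloride | Fc1c([Mg]Cl)c(Br)c(Br)cc1Br
F6 | step 2 | 2-methoxyphenol | COc1ccccc1O
F7 | step 2 | 2,3,5-tribromo-6-(2-methoxyphenoxy)benzaldehyde | COc1ccccc1Oc1c(C=O)c(Br)c(Br)cc1Br
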